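**Plan**

- Numbering: each tetrahydrofuran is O1, C2 (aryl), C3 (C9H2OH), C4 (OH and C7'H2Ar), C5. Unit A has outer ring a on C7' and biaryl ring b on C2; unit B has biaryl ring c on C7' and outer ring d on C2.
- Cuts, in retrosynthetic order: both O1–C2 bonds (to an open-chain bis-triol), the ring b–ring c biaryl bond, then in each half the C4–C7' and C4–OH bonds of an (R)-3-(arylmethyl)butyrolactone, which goes back to an aryl aldehyde and dimethyl succinate.
- Forward: two lactones by Stobbe condensation, asymmetric hydrogenation and reduction–lactonisation; α-hydroxylation and dianion benzylation attach rings a and c; Miyaura/Suzuki coupling joins rings b and c; MOM removal and LiAlH4 open both lactones; one oxidase step closes both tetrahydrofurans; hydrogenolysis frees rings a and c.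
- Enabling feature: each C2 is a benzylic CH2 para to the free phenol of ring b or ring d, so it can be dehydrogenated to a p-quinone methide, and O5 on C5 is the only hydroxyl that reaches C2 through a five-membered ring. Rings a and c stay benzyl ethers until the last step, which keeps both C7' methylenes inert.
- Stereochemistry: C3 from Rh–DuPhos hydrogenation of the half-esters, C4 from benzylation of the lactone dianion anti to the C3 arylmethyl group, C2 from ring closure trans to C9 under control of C3.

Key step: step 21

Remark: lactones are numbered as oxolan-2-ones (lactone C3 = unit C4, lactone C4 = unit C3).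
Remark: (S,S)-Et-DuPhos is assumed to be the ligand antipode that gives the R acids 5 and 17; if the sense is the opposite, the (R,R) ligand is used.
Remark: in step 21 unit B (unhindered ring d) is assumed to react before unit A; the order does not change the product, and the exocyclic double-bond geometry of the transient quinone methides is left open.

**Route**

Step 1
Reactants: 1 5-bromovanillin
Product: 2 3-bromo-5-methoxy-4-(methoxymethoxy)benzaldehyde
Conditions: MOMCl, iPr2NEt, CH2Cl2, 0 °C to rt
Reagents that add atoms: chloromethyl methyl ether, COCCl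
Why: O-alkylation of the phenol (MOM protection); the acetal ether should tolerate the alkoxide, amide-base, hydride and palladium steps ahead and can later be removed by acid without loss of benzyl ethers.

Step 2
Reactants: 2 3-bromo-5-methoxy-4-(methoxymethoxy)benzaldehyde; 3 dimethyl succinate
Product: 4 (E)-4-[3-bromo-5-methoxy-4-(methoxymethoxy)phenyl]-3-(methoxycarbonyl)but-3-enoic acid
Conditions: NaOMe, MeOH, reflux; then aq. HCl to pH 2
Reagents that add atoms: none
Why: Stobbe condensation of a non-enolisable aryl aldehyde with a succinic diester, which should give the (E)-arylidenesuccinic monoester with the free acid on the CH2 arm.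

Step 3
Reactants: 4 (E)-arylidenesuccinic half-ester of ring b
Product: 5 (3R)-4-[3-bromo-5-methoxy-4-(methoxymethoxy)phenyl]-3-(methoxycarbonyl)butanoic acid
Conditions: H2 (5 bar), [Rh(cod)((S,S)-Et-DuPhos)]BF4 (1 mol %), NaOMe (10 mol %), MeOH, rt
Reagents that add atoms: none
Why: Rh–bisphospholane asymmetric hydrogenation of an itaconate-type half-ester bound through its carboxylate; the ligand sets the stereocentre (R, the later C3 of unit A), and the cationic Rh catalyst should leave the aryl bromide and the MOM ether untouched.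

Step 4
Reactants: 5 (3R)-half-ester of ring b
Product: 7 (4R)-4-[3-bromo-5-methoxy-4-(methoxymethoxy)benzyl]oxolan-2-one, via hydroxy acid 6 (not isolated)
Conditions: KOH (1 equiv), CaCl2, NaBH4, EtOH, −10 °C to rt; then 1 M HCl, 0 °C to rt
Reagents that add atoms: none
Why: chemoselective calcium borohydride reduction of the ester beside the carboxylate salt, then acid-promoted lactonisation of the γ-hydroxy acid; the stereocentre is not involved.

Step 5
Reactants: 7 (4R)-lactone of ring b
Product: 9 (3R,4S)-4-[3-bromo-5-methoxy-4-(methoxymethoxy)benzyl]-3-hydroxyoxolan-2-one, via potassium enolate 8 (not isolated)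
Conditions: KHMDS, THF, −78 °C; then 2-(phenylsulfonyl)-3-phenyloxaziridine, −78 °C; aq. NH4Cl
Reagents that add atoms: 2-(phenylsulfonyl)-3-phenyloxaziridine, O=S(=O)(c1ccccc1)N1OC1c1ccccc1
Why: Davis oxidation of the lactone enolate; oxygen should be delivered anti to the C4 arylmethyl group (trans alcohol), and this centre is made planar again in step 7, so its configuration is not critical.

Step 6
Reactants: 10 4-(benzyloxy)-3-methoxybenzyl alcohol
Product: 11 4-(benzyloxy)-3-methoxybenzyl bromide
Conditions: PBr3, Et2O, 0 °C; used crude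
Reagents that add atoms: phosphorus tribromide, BrP(Br)Br
Why: bromination of a benzylic alcohol through its bromophosphite; the electron-rich bromide is labile and is taken on without purification.

Step 7
Reactants: 9 trans-hydroxylactone of ring b; 11 4-(benzyloxy)-3-methoxybenzyl bromide
Product: 13 (3S,4S)-3-[4-(benzyloxy)-3-methoxybenzyl]-4-[3-bromo-5-methoxy-4-(methoxymethoxy)benzyl]-3-hydroxyoxolan-2-one, via dilithium enediolate 12 (not isolated)
Conditions: LDA (2.2 equiv), THF/DMPU, −78 to −40 °C; then 11, −78 to −20 °C; aq. NH4Cl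
Reagents that add atoms: none
Why: C-alkylation of the α-hydroxy lactone dianion; the bromide should approach planar lactone C3 from the face opposite the C4 arylmethyl group, placing the new benzyl trans to it and the hydroxyl cis (3S,4S), which sets C4 of unit A.

Step 8
Reactants: 14 vanillin
Product: 15 3-methoxy-4-(methoxymethoxy)benzaldehyde
Conditions: MOMCl, iPr2NEt, CH2Cl2, 0 °C to rt
Reagents that add atoms: chloromethyl methyl ether, COCCl
Why: MOM protection of the phenol by O-alkylation, for the same reasons as in step 1.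

Step 9
Reactants: 15 3-methoxy-4-(methoxymethoxy)benzaldehyde; 3 dimethyl succinate
Product: 16 (E)-3-(methoxycarbonyl)-4-[3-methoxy-4-(methoxymethoxy)phenyl]but-3-enoic acid
Conditions: NaOMe, MeOH, reflux; then aq. HCl to pH 2
Reagents that add atoms: none
Why: Stobbe condensation, as in step 2, expected to give the (E)-half-ester.

Step 10
Reactants: 16 (E)-arylidenesuccinic half-ester of ring d
Product: 17 (3R)-3-(methoxycarbonyl)-4-[3-methoxy-4-(methoxymethoxy)phenyl]butanoic acid
Conditions: H2 (5 bar), [Rh(cod)((S,S)-Et-DuPhos)]BF4 (1 mol %), NaOMe (10 mol %), MeOH, rt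
Reagents that add atoms: none
Why: Rh–bisphospholane asymmetric hydrogenation as in step 3; the ligand sets the stereocentre (R, the later C3 of unit B).

Step 11
Reactants: 17 (3R)-half-ester of ring d
Product: 19 (4R)-4-[3-methoxy-4-(methoxymethoxy)benzyl]oxolan-2-one, via hydroxy acid 18 (not isolated)
Conditions: KOH (1 equiv), CaCl2, NaBH4, EtOH, −10 °C to rt; then 1 M HCl, 0 °C to rt
Reagents that add atoms: none
Why: ester-selective calcium borohydride reduction and lactonisation as in step 4; the stereocentre is untouched.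

Step 12
Reactants: 19 (4R)-lactone of ring d
Product: 21 (3R,4S)-3-hydroxy-4-[3-methoxy-4-(methoxymethoxy)benzyl]oxolan-2-one, via potassium enolate 20 (not isolated)
Conditions: KHMDS, THF, −78 °C; then 2-(phenylsulfonyl)-3-phenyloxaziridine, −78 °C; aq. NH4Cl
Reagents that add atoms: 2-(phenylsulfonyl)-3-phenyloxaziridine, O=S(=O)(c1ccccc1)N1OC1c1ccccc1
Why: Davis oxidation of the lactone enolate anti to the C4 arylmethyl group, as in step 5.

Step 13
Reactants: 1 5-bromovanillin
Product: 22 4-(benzyloxy)-3-bromo-5-methoxybenzaldehyde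
Conditions: BnBr, K2CO3, DMF, 60 °C
Reagents that add atoms: benzyl bromide, BrCc1ccccc1
Why: Williamson benzylation of the phenoxide; the benzyl ether of ring c has to survive acid, base, hydride and the oxidase step and is removed only at the end.

Step 14
Reactants: 22 4-(benzyloxy)-3-bromo-5-methoxybenzaldehyde
Product: 23 [4-(benzyloxy)-3-bromo-5-methoxyphenyl]methanol
Conditions: NaBH4, MeOH/THF, 0 °C; aq. NH4Cl
Reagents that add atoms: none
Why: borohydride reduction of an aryl aldehyde, which leaves the aryl bromide and the benzyl ether intact.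

Step 15
Reactants: 23 [4-(benzyloxy)-3-bromo-5-methoxyphenyl]methanol
Product: 24 4-(benzyloxy)-3-bromo-5-methoxybenzyl bromide
Conditions: PBr3, CH2Cl2, 0 °C
Reagents that add atoms: phosphorus tribromide, BrP(Br)Br
Why: bromination of the benzylic alcohol through its bromophosphite, as in step 6.

Step 16
Reactants: 21 trans-hydroxylactone of ring d; 24 4-(benzyloxy)-3-bromo-5-methoxybenzyl bromide
Product: 26 (3S,4S)-3-[4-(benzyloxy)-3-bromo-5-methoxybenzyl]-3-hydroxy-4-[3-methoxy-4-(methoxymethoxy)benzyl]oxolan-2-one, via dilithium enediolate 25 (not isolated)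
Conditions: LDA (2.2 equiv), THF/DMPU, −78 to −40 °C; then 24, −78 to −20 °C; aq. NH4Cl
Reagents that add atoms: none
Why: dianion benzylation as in step 7; attack anti to the C4 arylmethyl group should give the 3S,4S lactone and so set C4 of unit B, the aryl bromide of 24 being inert to the enediolate.

Step 17
Reactants: 26 unit B lactone (aryl bromide on ring c)
Product: 27 (3S,4S)-3-[4-(benzyloxy)-3-methoxy-5-(4,4,5,5-tetramethyl-1,3,2-dioxaborolan-2-yl)benzyl]-3-hydroxy-4-[3-methoxy-4-(methoxymethoxy)benzyl]oxolan-2-one
Conditions: B2pin2, Pd(dppf)Cl2 (5 mol %), KOAc, 1,4-dioxane, 85 °C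
Reagents that add atoms: bis(pinacolato)diboron, CC1(C)OB(OC1(C)C)B1OC(C)(C)C(C)(C)O1
Why: Miyaura borylation of the aryl bromide; the weak acetate base should leave the lactone and the tertiary alcohol intact.

Step 18
Reactants: 13 unit A lactone (aryl bromide on ring b); 27 unit B lactone (pinacol boronate on ring c)
Product: 28 biaryl bis-lactone (rings b and c joined; rings a and c O-benzyl, rings b and d O-MOM)
Conditions: Pd(OAc)2 (5 mol %), SPhos (10 mol %), K3PO4, toluene/H2O, 70 °C; work-up at pH 4
Reagents that add atoms: none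
Why: Suzuki–Miyaura coupling forming the ring b–ring c bond, with a dialkylbiarylphosphine ligand because each partner has an ortho alkoxy group; the biaryl has only two ortho substituents and no stable axis to control, and the mildly acidic work-up re-closes any lactone opened by the base.

Step 19
Reactants: 28 biaryl bis-lactone
Product: 29 bis-phenol bis-lactone (free 4-OH on rings b and d)
Conditions: 3 M HCl, MeOH/THF, 45 °C
Reagents that add atoms: none
Why: acid-catalysed acetal cleavage of the two aryl MOM ethers with methanol as formaldehyde acceptor; benzyl ethers, lactones and tertiary alcohols are stable, and no free 1,2- or 1,3-diol is present yet that could be tied up as a methylene acetal.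

Step 20
Reactants: 29 bis-phenol bis-lactone
Product: 30 open-chain hexaol with free phenols on rings b and d and benzyl ethers on rings a and c
Conditions: LiAlH4 (excess), THF, 0 °C to rt; aq. Rochelle salt
Reagents that add atoms: none
Why: LiAlH4 reduction of both α-hydroxy-γ-lactones to 1,2,4-triols, a reduction well known for free-phenolic hydroxylactone lignans; neither stereocentre carries an acidic hydrogen, so both are retained.

Step 21
Reactants: 30 open-chain hexaol
Product: 34 target with rings a and c as benzyl ethers, via ring-d quinone methide 31 (not isolated), via mono-tetrahydrofuran 32 (not isolated), via ring-b quinone methide 33 (not isolated)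
Conditions: eugenol oxidase or vanillyl alcohol oxidase variant with widened substrate channel, air (O2), catalase, 50 mM potassium phosphate pH 7.5, 20% v/v DMSO, 30 °C
Reagents that add atoms: none
Why: Proposed new method: the oxidase binds the para-phenolate of ring d and then of ring b, its flavin abstracts hydride from the benzylic C2–H to give a p-quinone methide (31, then 33), the C5 hydroxyl adds to the exocyclic carbon in place of water, and O2 reoxidises the flavin to give H2O2. The closest known reactions are the dehydrogenation–hydration of 4-alkylphenols by vanillyl alcohol oxidase and eugenol oxidase and the DDQ-induced cyclisation of phenolic dibenzylbutanediols to 2-aryltetrahydrofurans. Both tetrahydrofurans close by 5-exo-trig attack of O5 on C2, since O9 and the C4 hydroxyl could reach C2 only through four-membered rings. Each new C2 centre is controlled by the adjacent C3 centre: allylic 1,3-strain holds C3–H in the plane of the quinone methide, so O5 arrives from the face of the C4 arm and the aryl group ends trans to C9H2OH (2S), which is also the more stable 2,3-trans ring, provided the enzyme pocket does not override this substrate control. The step needs site selectivity for C2 over C7', and the substrate secures it because rings a and c are benzyl ethers and cannot form the phenolate the flavoenzyme requires, so only the methylenes para to the free phenols of rings b and d can be dehydrogenated. The reaction should be stopped once 32 is consumed, because the product still has a para-hydroxybenzylic C2–H that could be oxidised further.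

Step 22
Reactants: 34 target with rings a and c as benzyl ethers
Product: 35 CNP0269573.1
Conditions: H2 (1 atm), 10% Pd/C, EtOAc/MeOH, rt, stopped at full debenzylation
Reagents that add atoms: none
Why: hydrogenolysis of the two aryl benzyl ethers; under neutral conditions at 1 atm, ArO–CH2Ph cleavage should be much faster than cleavage of the benzylic C2–O1 bonds of the tetrahydrofurans.

**Compound list**

1 | 5-bromovanillin (3-bromo-4-hydroxy-5-methoxybenzaldehyde) | COc1cc(C=O)cc(Br)c1O | starting material
2 | 3-bromo-5-methoxy-4-(methoxymethoxy)benzaldehyde | COCOc1c(Br)cc(C=O)cc1OC | intermediate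
3 | dimethyl succinate | COC(=O)CCC(=O)OC | starting material
4 | (E)-4-[3-bromo-5-methoxy-4-(methoxymethoxy)phenyl]-3-(methoxycarbonyl)but-3-enoic acid | COC(=O)/C(CC(=O)O)=C/c1cc(Br)c(OCOC)c(OC)c1 | intermediate
5 | (3R)-4-[3-bromo-5-methoxy-4-(methoxymethoxy)phenyl]-3-(methoxycarbonyl)butanoic acid | COC(=O)[C@H](Cc1cc(Br)c(OCOC)c(OC)c1)CC(=O)O | intermediate
6 | (3R)-4-[3-bromo-5-methoxy-4-(methoxymethoxy)phenyl]-3-(hydroxymethyl)butanoic acid (not isolated) | OC[C@H](Cc1cc(Br)c(OCOC)c(OC)c1)CC(=O)O | intermediate
7 | (4R)-4-[3-bromo-5-methoxy-4-(methoxymethoxy)benzyl]oxolan-2-one | O=C1C[C@@H](Cc2cc(Br)c(OCOC)c(OC)c2)CO1 | intermediate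
8 | potassium enolate of 7, C4 configuration unchanged (not isolated) | [K+].[O-]C1=C[C@@H](Cc2cc(Br)c(OCOC)c(OC)c2)CO1 | intermediate
9 | (3R,4S)-4-[3-bromo-5-methoxy-4-(methoxymethoxy)benzyl]-3-hydroxyoxolan-2-one (trans) | O[C@H]1C(=O)OC[C@@H]1Cc1cc(Br)c(OCOC)c(OC)c1 | intermediate
10 | 4-(benzyloxy)-3-methoxybenzyl alcohol | COc1cc(CO)ccc1OCc1ccccc1 | starting material
11 | 4-(benzyloxy)-3-methoxybenzyl bromide | COc1cc(CBr)ccc1OCc1ccccc1 | intermediate
12 | dilithium 2,3-enediolate of 9, C4 configuration unchanged (not isolated) | [Li+].[Li+].[O-]C1=C([O-])[C@@H](Cc2cc(Br)c(OCOC)c(OC)c2)CO1 | intermediate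
13 | (3S,4S)-3-[4-(benzyloxy)-3-methoxybenzyl]-4-[3-bromo-5-methoxy-4-(methoxymethoxy)benzyl]-3-hydroxyoxolan-2-one (unit A lactone) | COc1cc(C[C@@]2(O)C(=O)OC[C@@H]2Cc2cc(Br)c(OCOC)c(OC)c2)ccc1OCc1ccccc1 | intermediate
14 | vanillin | COc1cc(C=O)ccc1O | starting material
15 | 3-methoxy-4-(methoxymethoxy)benzaldehyde | COCOc1ccc(C=O)cc1OC | intermediate
16 | (E)-3-(methoxycarbonyl)-4-[3-methoxy-4-(methoxymethoxy)phenyl]but-3-enoic acid | COC(=O)/C(CC(=O)O)=C/c1ccc(OCOC)c(OC)c1 | intermediate
17 | (3R)-3-(methoxycarbonyl)-4-[3-methoxy-4-(methoxymethoxy)phenyl]butanoic acid | COC(=O)[C@H](Cc1ccc(OCOC)c(OC)c1)CC(=O)O | intermediate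
18 | (3R)-3-(hydroxymethyl)-4-[3-methoxy-4-(methoxymethoxy)phenyl]butanoic acid (not isolated) | OC[C@H](Cc1ccc(OCOC)c(OC)c1)CC(=O)O | intermediate
19 | (4R)-4-[3-methoxy-4-(methoxymethoxy)benzyl]oxolan-2-one | O=C1C[C@@H](Cc2ccc(OCOC)c(OC)c2)CO1 | intermediate
20 | potassium enolate of 19, C4 configuration unchanged (not isolated) | [K+].[O-]C1=C[C@@H](Cc2ccc(OCOC)c(OC)c2)CO1 | intermediate
21 | (3R,4S)-3-hydroxy-4-[3-methoxy-4-(methoxymethoxy)benzyl]oxolan-2-one (trans) | O[C@H]1C(=O)OC[C@@H]1Cc1ccc(OCOC)c(OC)c1 | intermediate
22 | 4-(benzyloxy)-3-bromo-5-methoxybenzaldehyde | COc1cc(C=O)cc(Br)c1OCc1ccccc1 | intermediate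
23 | [4-(benzyloxy)-3-bromo-5-methoxyphenyl]methanol | COc1cc(CO)cc(Br)c1OCc1ccccc1 | intermediate
24 | 4-(benzyloxy)-3-bromo-5-methoxybenzyl bromide | COc1cc(CBr)cc(Br)c1OCc1ccccc1 | intermediate
25 | dilithium 2,3-enediolate of 21, C4 configuration unchanged (not isolated) | [Li+].[Li+].[O-]C1=C([O-])[C@@H](Cc2ccc(OCOC)c(OC)c2)CO1 | intermediate
26 | (3S,4S)-3-[4-(benzyloxy)-3-bromo-5-methoxybenzyl]-3-hydroxy-4-[3-methoxy-4-(methoxymethoxy)benzyl]oxolan-2-one (unit B lactone) | COc1cc(C[C@@]2(O)C(=O)OC[C@@H]2Cc2ccc(OCOC)c(OC)c2)cc(Br)c1OCc1ccccc1 | intermediate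
27 | (3S,4S)-3-[4-(benzyloxy)-3-methoxy-5-(4,4,5,5-tetramethyl-1,3,2-dioxaborolan-2-yl)benzyl]-3-hydroxy-4-[3-methoxy-4-(methoxymethoxy)benzyl]oxolan-2-one | COc1cc(C[C@@]2(O)C(=O)OC[C@@H]2Cc2ccc(OCOC)c(OC)c2)cc(B2OC(C)(C)C(C)(C)O2)c1OCc1ccccc1 | intermediate
28 | biaryl bis-lactone: 13 and 26 joined through the former C–Br carbons of rings b and c; both lactones 3S,4S; rings a and c O-benzyl, rings b and d O-MOM | COc1cc(C[C@@]2(O)C(=O)OC[C@@H]2Cc2cc(OC)c(OCOC)c(-c3cc(C[C@@]4(O)C(=O)OC[C@@H]4Cc4ccc(OCOC)c(OC)c4)cc(OC)c3OCc3ccccc3)c2)ccc1OCc1ccccc1 | intermediate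
29 | bis-phenol bis-lactone: 28 with both MOM groups replaced by H | COc1cc(C[C@@]2(O)C(=O)OC[C@@H]2Cc2cc(OC)c(O)c(-c3cc(C[C@@]4(O)C(=O)OC[C@@H]4Cc4ccc(O)c(OC)c4)cc(OC)c3OCc3ccccc3)c2)ccc1OCc1ccccc1 | intermediate
30 | open-chain hexaol: two (2S,3S)-2,3-bis(arylmethyl)butane-1,2,4-triol units on the b–c biaryl; free phenols on rings b and d, benzyl ethers on rings a and c | COc1cc(C[C@@](O)(CO)[C@H](CO)Cc2cc(OC)c(O)c(-c3cc(C[C@@](O)(CO)[C@H](CO)Cc4ccc(O)c(OC)c4)cc(OC)c3OCc3ccccc3)c2)ccc1OCc1ccccc1 | intermediate
31 | ring-d p-quinone methide of 30, C2 of unit B as exocyclic =CH (not isolated) | COc1cc(C[C@@](O)(CO)[C@H](CO)Cc2cc(OC)c(O)c(-c3cc(C[C@@](O)(CO)[C@H](CO)C=C4C=CC(=O)C(OC)=C4)cc(OC)c3OCc3ccccc3)c2)ccc1OCc1ccccc1 | intermediate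
32 | mono-tetrahydrofuran: unit B closed (2S,3R,4S), unit A still open (not isolated) | COc1cc(C[C@@](O)(CO)[C@H](CO)Cc2cc(OC)c(O)c(-c3cc(C[C@@]4(O)CO[C@H](c5ccc(O)c(OC)c5)[C@H]4CO)cc(OC)c3OCc3ccccc3)c2)ccc1OCc1ccccc1 | intermediate
33 | ring-b p-quinone methide of 32, C2 of unit A as exocyclic =CH (not isolated) | COc1cc(C[C@@](O)(CO)[C@H](CO)C=C2C=C(OC)C(=O)C(c3cc(C[C@@]4(O)CO[C@H](c5ccc(O)c(OC)c5)[C@H]4CO)cc(OC)c3OCc3ccccc3)=C2)ccc1OCc1ccccc1 | intermediate
34 | target with the 4-OH of rings a and c as benzyl ethers; both tetrahydrofurans 2S,3R,4S | COc1cc(C[C@@]2(O)CO[C@H](c3cc(OC)c(O)c(-c4cc(C[C@@]5(O)CO[C@H](c6ccc(O)c(OC)c6)[C@H]5CO)cc(OC)c4OCc4ccccc4)c3)[C@H]2CO)ccc1OCc1ccccc1 | intermediate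
35 | CNP0269573.1: two (2S,3R,4S)-2-aryl-4-(arylmethyl)-3-(hydroxymethyl)oxolan-4-ol units joined ring b C5 to ring c C5, all four rings 4-hydroxy-3-methoxyphenyl | COc1cc(C[C@@]2(O)CO[C@H](c3cc(OC)c(O)c(-c4cc(C[C@@]5(O)CO[C@H](c6ccc(O)c(OC)c6)[C@H]5CO)cc(OC)c4O)c3)[C@H]2CO)ccc1O | target

**Step count and risks**

Total: 22 steps. Longest linear sequence: 12 steps (8, 9, 10, 11, 12, 16, 17, 18, 19, 20, 21, 22).

Step 21 (proposed new method). What may go wrong:
- the large, partly lipophilic substrate may be excluded from the closed active site, so that no hydride transfer takes place;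
- water may capture the enzyme-bound quinone methide, or it may tautomerise to the C2=C3 styrene, before O5 adds;
- ring a or ring c may attack C2 through carbon, giving a six-membered carbocycle;
- the product may be oxidised further at its remaining C2–H.

The fallback uses known chemistry and gives up the biocatalyst. Compound 30 is treated with DDQ (2.1 equiv) in dry 1,4-dioxane at rt. The two free phenols should be dehydrogenated to the same quinone methides, which close through O5 in the absence of water, while the benzyl ethers again keep C7' untouched. This is the established quinone-mediated cyclisation of phenolic dibenzylbutanediol lignans to 2-aryltetrahydrofurans. The fallback sets out from 30 and returns to the route at 34; it makes no new compound (F0).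

Step 7. What may go wrong: incomplete C-alkylation of the aggregated dilithium enediolate, competing O-benzylation of its alkoxide, and attack of the excess amide base on the aryl bromide. The fallback avoids the dianion. From 9, 2-methoxypropene with catalytic PPTS (CH2Cl2, 0 °C) should give the 2-methoxypropan-2-yl ether F1. One equivalent of LDA (THF, −78 °C) and bromide 11 should then give the C-benzylated acetal F2, again by attack anti to the C4 arylmethyl group. PPTS in MeOH at rt removes the acetal and returns the route to 13.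

Step 18. What may go wrong: protodeboronation of the ortho-alkoxy boronate and hydroxide-induced opening of the lactones during a slow coupling, with homocoupling as a side path. The fallback is a base-free Stille coupling. From 26, hexamethylditin and Pd(PPh3)4 (toluene, 100 °C) should give the aryl trimethylstannane F3. This is coupled with bromide 13 (Pd(PPh3)4, CuI, CsF, DMF, 45 °C) and returns to the route at 28.

Further compounds
F0 | step 21 | none | none
F1 | step 7 | (3R,4S)-4-[3-bromo-5-methoxy-4-(methoxymethoxy)benzyl]-3-[(2-methoxypropan-2-yl)oxy]oxolan-2-one | COC(C)(C)O[C@H]1C(=O)OC[C@@H]1Cc1cc(Br)c(OCOC)c(OC)c1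
F2 | step 7 | (3S,4S)-3-[4-(benzyloxy)-3-methoxybenzyl]-4-[3-bromo-5-methoxy-4-(methoxymethoxy)benzyl]-3-[(2-methoxypropan-2-yl)oxy]oxolan-2-one | COc1cc(C[C@@]2(OC(C)(C)OC)C(=O)OC[C@@H]2Cc2cc(Br)c(OCOC)c(OC)c2)ccc1OCc1ccccc1
F3 | step 18 | (3S,4S)-3-[4-(benzyloxy)-3-methoxy-5-(trimethylstannyl)benzyl]-3-hydroxy-4-[3-methoxy-4-(methoxymethoxy)benzyl]oxolan-2-one | COc1cc(C[C@@]2(O)C(=O)OC[C@@H]2Cc2ccc(OCOC)c(OC)c2)cc([Sn](C)(C)C)c1OCc1ccccc1
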